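**Retrosynthetic overview**
- Target 15 comes from flavonol tribenzyl ether 14 by hydrogenolysis, and 14 from chroman-3-one 12 by oxidation of the C4 methylene and tautomerisation.
- 12 comes from aryl propargyl ether 11 by gold-catalysed alkyne oxidation and arene C–H functionalisation, which forms C3=O and the C4–C4a bond together. Ring C is the only ring built; rings A and B are bought.
- The strategy rests on this feature: C4 is bonded to C4a, the only unsubstituted carbon ortho to O1 on ring A (the other ortho carbon, C8, carries OMe), and the neighbouring C3 bears oxygen. The unit O1–C2–C3(O)–C4 is therefore a 1-arylpropargyl ether of the ring A phenol.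
- 11 comes from a Mitsunobu union of propargylic alcohol 6 (ring B aldehyde 4 plus ethynylmagnesium bromide 5) with 3-hydroxy-4,5-dimethoxybenzaldehyde 7. The hydroxyl of 7 is O1, and its formyl carbon is turned into the C5 oxygen by Baeyer–Villiger oxidation and benzylation.

Key step: step 8

Remark on the chemistry: O1 is flanked by the C8 methoxy group, so it has to be the hydroxyl that 7 already carries. The Mitsunobu reaction is therefore run on 7 itself and the formyl group is converted into the benzyloxy group afterwards; etherifying the phenol obtained from the formyl group instead would lead to the 5,6,7-oxygenated isomer. The target has no stereocentre; the future C2 is carried as a racemate from step 4 and becomes sp2 in step 9. Flavonoid numbering (O1, C2–C4, C4a, C5–C8, C8a) is used throughout.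

**Route**

Step 1
Reactants: 1 3,5-dihydroxy-4-methoxybenzoic acid
Product: 2 benzyl 3,5-bis(benzyloxy)-4-methoxybenzoate
Conditions: BnBr (3.5 equiv), K2CO3, DMF, 60 °C
Reagents that add atoms: benzyl bromide, BrCc1ccccc1
Why: Williamson etherification and carboxylate alkylation: K2CO3 deprotonates both phenols and the acid, and SN2 attack on benzyl bromide should give the tribenzyl compound in one operation.

Step 2
Reactants: 2 benzyl 3,5-bis(benzyloxy)-4-methoxybenzoate
Product: 3 [3,5-bis(benzyloxy)-4-methoxyphenyl]methanol
Conditions: LiAlH4, THF, 0 °C to rt; then H2O, 15% aq. NaOH, H2O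
Reagents that add atoms: none
Why: Hydride reduction of the benzyl ester to the primary benzylic alcohol, with release of benzyl alcohol; aryl benzyl and methyl ethers are inert to LiAlH4.

Step 3
Reactants: 3 [3,5-bis(benzyloxy)-4-methoxyphenyl]methanol
Product: 4 3,5-bis(benzyloxy)-4-methoxybenzaldehyde
Conditions: MnO2 (excess), CH2Cl2, rt
Reagents that add atoms: none
Why: MnO2 oxidation is selective for benzylic alcohols and should stop at the aldehyde.

Step 4
Reactants: 4 3,5-bis(benzyloxy)-4-methoxybenzaldehyde; 5 ethynylmagnesium bromide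
Product: 6 1-[3,5-bis(benzyloxy)-4-methoxyphenyl]prop-2-yn-1-ol (racemic)
Conditions: THF, 0 °C to rt; then sat. aq. NH4Cl
Reagents that add atoms: none
Why: Grignard 1,2-addition of the acetylide to the aldehyde; the carbinol centre forms as a racemate, which is acceptable because this carbon ends as sp2 C2 of the flavonol.

Step 5
Reactants: 6 1-[3,5-bis(benzyloxy)-4-methoxyphenyl]prop-2-yn-1-ol (racemic); 7 3-hydroxy-4,5-dimethoxybenzaldehyde
Product: 8 3-({1-[3,5-bis(benzyloxy)-4-methoxyphenyl]prop-2-yn-1-yl}oxy)-4,5-dimethoxybenzaldehyde (racemic)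
Conditions: PPh3, DIAD, THF, 0 °C to rt
Reagents that add atoms: none
Why: Mitsunobu etherification: the phenol of 7, made more acidic by the meta formyl group, should displace the activated secondary propargylic oxyphosphonium by SN2, which puts the ether oxygen next to the methoxy group that becomes C8-OMe; the racemic centre is carried on.

Step 6
Reactants: 8 3-({1-[3,5-bis(benzyloxy)-4-methoxyphenyl]prop-2-yn-1-yl}oxy)-4,5-dimethoxybenzaldehyde (racemic)
Product: 10 3-({1-[3,5-bis(benzyloxy)-4-methoxyphenyl]prop-2-yn-1-yl}oxy)-4,5-dimethoxyphenol (racemic), via aryl formate 9 (not isolated)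
Conditions: mCPBA, CH2Cl2, 0 °C to rt; aq. NaHCO3/Na2S2O3 wash; then K2CO3 (cat.), MeOH, rt
Reagents that add atoms: mCPBA, O=C(OO)c1cccc(Cl)c1
Why: Baeyer–Villiger oxidation: the electron-rich trialkoxyaryl group (para methoxy) migrates in the Criegee intermediate to give the aryl formate, which mild methanolysis cleaves; the terminal alkyne and the ethers should not react with the peracid at this temperature.

Step 7
Reactants: 10 3-({1-[3,5-bis(benzyloxy)-4-methoxyphenyl]prop-2-yn-1-yl}oxy)-4,5-dimethoxyphenol (racemic)
Product: 11 1-(benzyloxy)-3-({1-[3,5-bis(benzyloxy)-4-methoxyphenyl]prop-2-yn-1-yl}oxy)-4,5-dimethoxybenzene (racemic)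
Conditions: BnBr, K2CO3, DMF, rt
Reagents that add atoms: benzyl bromide, BrCc1ccccc1
Why: Williamson etherification of the only free phenol; K2CO3 is too weak a base to deprotonate or isomerise the terminal alkyne.

Step 8
Reactants: 11 1-(benzyloxy)-3-({1-[3,5-bis(benzyloxy)-4-methoxyphenyl]prop-2-yn-1-yl}oxy)-4,5-dimethoxybenzene (racemic)
Product: 12 5-(benzyloxy)-2-[3,5-bis(benzyloxy)-4-methoxyphenyl]-7,8-dimethoxychroman-3-one (racemic)
Conditions: Me4tBuXPhosAuNTf2 (5 mol %), 2,6-dichloropyridine N-oxide (1.3 equiv), 1,2-dichloroethane, rt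
Reagents that add atoms: 2,6-dichloropyridine N-oxide, [O-][n+]1c(Cl)cccc1Cl
Why: The cationic monovalent gold complex activates the terminal alkyne, the N-oxide oxygen adds to the internal carbon with gold at the terminus, and loss of 2,6-dichloropyridine leaves an α-oxo gold carbene whose carbene carbon is the future C4 and whose carbonyl is C3=O. Ring A then attacks the carbene carbon in an intramolecular Friedel–Crafts-type substitution, and rearomatisation with protodeauration releases the ketone; this is the known gold-catalysed oxidative cyclisation of aryl propargyl ethers to chroman-3-ones. Ring C closes as a six-membered ring through C4–C4a, with the arene bond C4a–C8a inside the new ring and the C=Au bond outside it. No stereocentre is created, since C2 is the racemic centre from step 4 and is flattened in step 9. The step needs oxygen delivery to the internal alkyne carbon, which the terminal alkyne secures, and attack at C4a, which is the only unsubstituted carbon ortho to O1 (the other ortho carbon carries the C8 methoxy group) and is activated by O1, the C5 benzyloxy group and the para C7 methoxy group, whereas attack by ring B would have to close a five-membered indan-2-one. The bulky biaryl phosphine and the hindered, weakly basic N-oxide are chosen to disfavour direct 6-endo hydroarylation to the 2H-chromene, a second oxidation of the carbene, and acid-promoted ionisation of the propargylic ether.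

Step 9
Reactants: 12 5-(benzyloxy)-2-[3,5-bis(benzyloxy)-4-methoxyphenyl]-7,8-dimethoxychroman-3-one (racemic)
Product: 14 5-(benzyloxy)-2-[3,5-bis(benzyloxy)-4-methoxyphenyl]-3-hydroxy-7,8-dimethoxy-4H-chromen-4-one, via diketone 13 (not isolated)
Conditions: SeO2 (1.3 equiv), 1,4-dioxane/H2O, 90 °C
Reagents that add atoms: selenium dioxide, O=[Se]=O
Why: Riley oxidation: SeO2 should attack the enol at C4, the only α-carbon with two hydrogens and hence the only one that can become a carbonyl, and diketone 13 then tautomerises through its C2–H to the aromatic 3-hydroxychromen-4-one, which removes the C2 stereocentre; the neutral conditions avoid enolate oxygenation at C2 and base-induced oxygenolysis of the flavonol.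

Step 10
Reactants: 14 5-(benzyloxy)-2-[3,5-bis(benzyloxy)-4-methoxyphenyl]-3-hydroxy-7,8-dimethoxy-4H-chromen-4-one
Product: 15 3,5-dihydroxy-2-(3,5-dihydroxy-4-methoxyphenyl)-7,8-dimethoxy-4H-chromen-4-one (CNP0165950.0)
Conditions: H2 (1 atm), 10% Pd/C, THF/MeOH, rt
Reagents that add atoms: none
Why: Catalytic hydrogenolysis should cleave the three aryl benzyl ethers, while the methyl ethers and the chromone C2=C3 bond (part of a vinylogous ester) are not reduced at 1 atm.

**Compound list**
1 | 3,5-dihydroxy-4-methoxybenzoic acid | COc1c(O)cc(C(=O)O)cc1O | starting material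
2 | benzyl 3,5-bis(benzyloxy)-4-methoxybenzoate | COc1c(OCc2ccccc2)cc(C(=O)OCc2ccccc2)cc1OCc1ccccc1 | intermediate
3 | [3,5-bis(benzyloxy)-4-methoxyphenyl]methanol | COc1c(OCc2ccccc2)cc(CO)cc1OCc1ccccc1 | intermediate
4 | 3,5-bis(benzyloxy)-4-methoxybenzaldehyde | COc1c(OCc2ccccc2)cc(C=O)cc1OCc1ccccc1 | intermediate
5 | ethynylmagnesium bromide | C#C[Mg]Br | starting material
6 | 1-[3,5-bis(benzyloxy)-4-methoxyphenyl]prop-2-yn-1-ol (racemic) | C#CC(O)c1cc(OCc2ccccc2)c(OC)c(OCc2ccccc2)c1 | intermediate
7 | 3-hydroxy-4,5-dimethoxybenzaldehyde | COc1cc(C=O)cc(O)c1OC | starting material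
8 | 3-({1-[3,5-bis(benzyloxy)-4-methoxyphenyl]prop-2-yn-1-yl}oxy)-4,5-dimethoxybenzaldehyde (racemic) | C#CC(Oc1cc(C=O)cc(OC)c1OC)c1cc(OCc2ccccc2)c(OC)c(OCc2ccccc2)c1 | intermediate
9 | 3-({1-[3,5-bis(benzyloxy)-4-methoxyphenyl]prop-2-yn-1-yl}oxy)-4,5-dimethoxyphenyl formate (racemic) | C#CC(Oc1cc(OC=O)cc(OC)c1OC)c1cc(OCc2ccccc2)c(OC)c(OCc2ccccc2)c1 | intermediate
10 | 3-({1-[3,5-bis(benzyloxy)-4-methoxyphenyl]prop-2-yn-1-yl}oxy)-4,5-dimethoxyphenol (racemic) | C#CC(Oc1cc(O)cc(OC)c1OC)c1cc(OCc2ccccc2)c(OC)c(OCc2ccccc2)c1 | intermediate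
11 | 1-(benzyloxy)-3-({1-[3,5-bis(benzyloxy)-4-methoxyphenyl]prop-2-yn-1-yl}oxy)-4,5-dimethoxybenzene (racemic) | C#CC(Oc1cc(OCc2ccccc2)cc(OC)c1OC)c1cc(OCc2ccccc2)c(OC)c(OCc2ccccc2)c1 | intermediate
12 | 5-(benzyloxy)-2-[3,5-bis(benzyloxy)-4-methoxyphenyl]-7,8-dimethoxychroman-3-one (racemic) | COc1cc(OCc2ccccc2)c2c(c1OC)OC(c1cc(OCc3ccccc3)c(OC)c(OCc3ccccc3)c1)C(=O)C2 | intermediate
13 | 5-(benzyloxy)-2-[3,5-bis(benzyloxy)-4-methoxyphenyl]-7,8-dimethoxychromane-3,4-dione (racemic) | COc1cc(OCc2ccccc2)c2c(c1OC)OC(c1cc(OCc3ccccc3)c(OC)c(OCc3ccccc3)c1)C(=O)C2=O | intermediate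
14 | 5-(benzyloxy)-2-[3,5-bis(benzyloxy)-4-methoxyphenyl]-3-hydroxy-7,8-dimethoxy-4H-chromen-4-one | COc1cc(OCc2ccccc2)c2c(=O)c(O)c(-c3cc(OCc4ccccc4)c(OC)c(OCc4ccccc4)c3)oc2c1OC | intermediate
15 | 3,5-dihydroxy-2-(3,5-dihydroxy-4-methoxyphenyl)-7,8-dimethoxy-4H-chromen-4-one | COc1cc(O)c2c(=O)c(O)c(-c3cc(O)c(OC)c(O)c3)oc2c1OC | target

**Step count and risks**
Total step count: 10. Longest linear sequence: 10 steps (1 to 15); 5 and 7 enter as bought building blocks.

Steps most likely to fail:

1. Step 8. The very electron-rich ring A may add directly to the gold-activated alkyne (6-endo hydroarylation) before the N-oxide does, the Lewis-acidic gold may ionise the doubly activated propargylic C–O bond, or the carbene may be oxidised a second time. Fallback, from 11 back to 12 without gold: heating 11 in N,N-diethylaniline at about 190 °C (aryl propargyl ether Claisen rearrangement, enolisation, 1,5-hydrogen shift and oxa-6π electrocyclisation, which can only end productively at the same free ortho carbon) should give 5-(benzyloxy)-2-[3,5-bis(benzyloxy)-4-methoxyphenyl]-7,8-dimethoxy-2H-chromene F1. Hydroboration with BH3·SMe2 in THF followed by NaOH/H2O2 should place the hydroxyl at C3, distal to ring A and trans to the C2 aryl group, to give 2,3-trans-5-(benzyloxy)-2-[3,5-bis(benzyloxy)-4-methoxyphenyl]-7,8-dimethoxychroman-3-ol F2 as a racemate. Dess–Martin periodinane in CH2Cl2 then rejoins the route at 12.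

2. Step 9. Oxidation may start at the C2 methine instead of the C4 methylene, or the flavonol may be oxidised further with ring cleavage. Fallback, from 12 to 14 by a reaction that only a methylene can undergo: condensation of 12 with N,N-dimethylformamide dimethyl acetal in toluene at 80 °C should give 5-(benzyloxy)-2-[3,5-bis(benzyloxy)-4-methoxyphenyl]-4-[(dimethylamino)methylidene]-7,8-dimethoxychroman-3-one F3 (racemic, double-bond geometry not defined). Cleavage of the enaminone C=C bond with NaIO4 in aqueous THF should give diketone 13, which tautomerises to 14.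

3. Step 5. The activated alcohol, benzylic to an electron-rich ring and propargylic, may ionise or react in the SN2' sense to give an allenyl ether, or the hydrazide may be alkylated in place of the hindered phenol. Fallback, from 6 to 8 by a different activation: acetylation of 6 (Ac2O, Et3N, DMAP, CH2Cl2) should give 1-[3,5-bis(benzyloxy)-4-methoxyphenyl]prop-2-yn-1-yl acetate F4 (racemic). Copper-catalysed propargylic substitution of F4 with phenol 7 ((CuOTf)2·C6H6, monovalent copper, a 2,6-bis(oxazolinyl)pyridine ligand, iPr2NEt), which runs through a copper allenylidene and is specific to terminal 1-arylpropargyl esters, should deliver 8.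

**Further compounds**
F1 | step 8 | 5-(benzyloxy)-2-[3,5-bis(benzyloxy)-4-methoxyphenyl]-7,8-dimethoxy-2H-chromene (racemic) | COc1cc(OCc2ccccc2)c2c(c1OC)OC(c1cc(OCc3ccccc3)c(OC)c(OCc3ccccc3)c1)C=C2
F2 | step 8 | 2,3-trans-5-(benzyloxy)-2-[3,5-bis(benzyloxy)-4-methoxyphenyl]-7,8-dimethoxychroman-3-ol (racemic, one enantiomer drawn) | O[C@H]1Cc2c(OCc3ccccc3)cc(OC)c(OC)c2O[C@@H]1c1cc(OCc2ccccc2)c(OC)c(OCc2ccccc2)c1
F3 | step 9 | 5-(benzyloxy)-2-[3,5-bis(benzyloxy)-4-methoxyphenyl]-4-[(dimethylamino)methylidene]-7,8-dimethoxychroman-3-one (racemic, double-bond geometry not defined) | COc1cc(OCc2ccccc2)c2c(c1OC)OC(c1cc(OCc3ccccc3)c(OC)c(OCc3ccccc3)c1)C(=O)C2=CN(C)C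
F4 | step 5 | 1-[3,5-bis(benzyloxy)-4-methoxyphenyl]prop-2-yn-1-yl acetate (racemic) | C#CC(OC(C)=O)c1cc(OCc2ccccc2)c(OC)c(OCc2ccccc2)c1
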